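The numbers in the tables are simulated with constants of no real substance; scatter was added.

At early times the south-east run already loses sight of part of its L: the gap, which is the charge less the L, J and E read, is 11.2 % at 0.333 min. It still stands at 8.90 % at 2.50 min, although L has meanwhile fallen by a factor of 8.86, so I read the late gap as mostly X, with whatever G remains.

- south-east: L 0.60 M; run made earlier
- flask: L 0.30 M; time 12 min

south-east run (percent of the L charged)

| time / min | L / % | J / % | E / % |
|---|---|---|---|
| 0.167 | 35.7 | 12.1 | 45.2 |
| 0.333 | 19.5 | 16.6 | 52.7 |
| 0.667 | 10.4 | 21.0 | 57.9 |
| 1.00 | 6.5 | 23.8 | 58.8 |
| 1.33 | 4.4 | 24.2 | 59.5 |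
| 2.00 | 2.2 | 28.3 | 60.3 |
| 2.50 | 2.2 | 28.9 | 60.0 |

(scatter of a reading: 0.5 percentage points)

1. at 12 min, what has stopped the reaction, if anything has (forward and back rates have come level / all of L has reacted / it is still moving)
2. how much of the L has reacted by 12 min
3. how much J there is at 12 min, in percent of the L charged
4. how much E there is at 12 min, in percent of the L charged
5. how much X there is at 12 min, in percent of the L charged
6. amount of J if the flask were left three thousand times as long, in percent of the L charged

- in percentages every species weighs as the L in it: one E counts as two
- steps that have been proposed: L -> J; 2 L -> E; L <-> G; J <-> X
- the reaction counts as stopped when no species that holds the L changes by six tenths of a point or more over the second half of the time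
- a reading of L is of its free form alone
- a reading of J is of its free form alone

My decision for the flask is whether to leave it past 12 min or to change its charge. The gap per J reads 0.325 at 2.00 min and 0.308 at 2.50 min, two figures that the scatter does not let me tell apart, so it is my own assumption, not something these readings show, that the exchange of J with X is fast, and on that assumption I hold it in balance. That gives me the resting split, the X standing per J once the balance holds, read as the last gap over J: 0.308. It carries the scatter of 0.5 percentage points on each reading, and because the gap also holds any remaining G, I treat it as a high reading. In the usual terms, E against the rest is under kinetic control, and J against X under thermodynamic control.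

The forecast gives E 46 %, J 30 %, X 24 %, conversion 99.8 % and long-run J 20 %, and its answer to what has stopped the reaction is it is still moving, on the ground that “the mixture is still moving at 12 min”. I borrow its E but part from it on the split: sharing the remainder by my resting split gives J 41.3 % and X 12.7 %, with the same J for the long-left flask. So I sample the flask at 12 min, leave it no longer, and look to the charge for any other share of J.

In the flask at 12.0 min, the outcome is that all of L has reacted: L 0 %, conversion >99.9 %, J 43.9 %, E 45.6 %, X 10.5 %, and long-run J 43.9 %.

    L → J (k = 0.0230 s⁻¹)
    2 L → E (k = 0.100 M⁻¹ s⁻¹)
    L ⇌ G (K = 0.550, k = 0.0130 s⁻¹)
    J ⇌ X (K = 0.240, k = 0.0480 s⁻¹)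

In this flask the forward half-life of J going to X, 0.24 min at 0.424 min, is far shorter than the 12 min of standing, and the flask holds 0.239 X per J, while my split of 0.308 on its E gives J 41.6 %. On the flask charged with 0.075 M of L, where E is 19.2 %, the same split gives J 61.8 %, and that flask holds 65.1 %.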